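**Plan**
Numbering: C1 = OCH2 of the decadienyl chain, C8 = acetoxy carbon, C10=C11 = exocyclic alkene, C12 = ring carbinol, C13 = ring O–CH, C14=C15 = isobutenyl alkene (C15 carries both methyls), C16 = lactone carbonyl.
Retrosynthetic cuts, in order: the C12 O–Si and C8 O–acetyl bonds; C8–C9 (vinylogous aldol to a C1–C8 enal); C10–C11 (acetaldehyde aldol/dehydration); the ring O–C13 bond (allyl-palladium lactonisation); C11–C12 (acetate aldol); the C1 ester C–O bond and the C8 oxidation level, back to nerol and (E)-3-methylpent-2-enoic acid.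
Forward order: the γ-lactone, the only ring, closes first through O–C13; the ethylidene is appended; its silyl dienolate is joined at C8–C9 to the nerol-derived enal; acetylation and desilylation finish.
Stereochemistry: C12 from a catalyst-controlled Mukaiyama acetate aldol; C13 relayed from C12 during ring closure; C8 from a catalyst-controlled vinylogous Mukaiyama aldol; 2Z from nerol, 6E from the SeO2 oxidation, exocyclic E from γ-attack through the s-trans dienolate.
Enabling feature: C13 is the lactone O-alkyl carbon and is allylic to C14=C15, and C15 bears two identical methyls, so a C13–C15 π-allyl can exchange its faces through C15 before the C16 carboxylate closes the five-membered ring at C13.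

Key step: step 8

Remark: metal alkoxides and carboxylates and the alkenylaluminate of step 2 are only protonated on aqueous work-up and are written as the neutral products; the acetylide of step 1, lithium enolates and covalent silyl or sulfonyl intermediates are numbered.

**Route**

Step 1
Reactants: 1 2-methylbut-3-yn-2-ol
Product: 3 4-methylpent-2-yne-1,4-diol, via dilithium alkoxide-acetylide 2 (not isolated)
Conditions: n-BuLi (2.1 equiv), THF, −78 → 0 °C; (CH2O)n, 0 °C → rt; H2O
Reagents that add atoms: paraformaldehyde (formaldehyde), C=O; n-butyllithium, [Li]CCCC (lithium, in 2 only)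
Why: Double deprotonation gives the alkoxide–acetylide, whose carbon terminus adds to formaldehyde (acetylide hydroxymethylation); no stereocentre is formed.

Step 2
Reactants: 3 4-methylpent-2-yne-1,4-diol
Product: 4 (E)-4-methylpent-2-ene-1,4-diol
Conditions: LiAlH4 (2 equiv), THF, reflux; H2O
Reagents that add atoms: none
Why: Alkoxide-directed trans-hydroalumination of the propargylic alcohol followed by protonolysis should give the (E)-alkene only.

Step 3
Reactants: 4 (E)-4-methylpent-2-ene-1,4-diol
Product: 5 (E)-4-hydroxy-4-methylpent-2-enal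
Conditions: MnO2 (10 equiv), CH2Cl2, rt
Reagents that add atoms: none
Why: MnO2 allylic oxidation touches only the primary allylic alcohol, since the tertiary carbinol cannot be oxidised, and the alkene geometry is retained.

Step 4
Reactants: 5 (E)-4-hydroxy-4-methylpent-2-enal
Product: 6 (E)-tert-butyl (2-methyl-5-oxopent-3-en-2-yl) carbonate
Conditions: Boc2O (2 equiv), DMAP (0.2 equiv), MeCN, rt
Reagents that add atoms: di-tert-butyl dicarbonate, CC(C)(C)OC(=O)OC(=O)OC(C)(C)C
Why: DMAP-catalysed O-tert-butoxycarbonylation acts on the only hydroxyl present, the enal is inert to the acylpyridinium, and the carbonate both installs the leaving group for step 8 and masks the OH before the silicon Lewis acid of step 5.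

Step 5
Reactants: 6 (E)-tert-butyl (2-methyl-5-oxopent-3-en-2-yl) carbonate; 7 1-(tert-butyldimethylsilyloxy)-1-methoxyethene
Product: 9 methyl (3S,4E)-6-(tert-butoxycarbonyloxy)-3-hydroxy-6-methylhept-4-enoate, via O-trichlorosilyl aldolate 8 (not isolated)
Conditions: SiCl4 (1.1 equiv), binaphthyl-2,2′-diamine-derived bisphosphoramide with an N,N′-dimethylpentane-1,5-diamine linker (2 mol %; the antipode that gives Si-face addition, assigned beforehand on cinnamaldehyde with 7), CH2Cl2, −78 °C; sat. aq. NaHCO3
Reagents that add atoms: silicon tetrachloride, Cl[Si](Cl)(Cl)Cl (in 8 only)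
Why: In this Lewis-base-catalysed, SiCl4-mediated Mukaiyama aldol the chiral phosphoramide-bound trichlorosilyl cation activates the conjugated aldehyde (the best substrate class for this catalyst), the ketene acetal adds 1,2 to the Si face, and C12 is thereby set as (S) under catalyst control.

Step 6
Reactants: 9 methyl (3S,4E)-6-(tert-butoxycarbonyloxy)-3-hydroxy-6-methylhept-4-enoate
Product: 10 methyl (3S,4E)-6-(tert-butoxycarbonyloxy)-3-(tert-butyldimethylsilyloxy)-6-methylhept-4-enoate
Conditions: TBSCl (1.3 equiv), imidazole (2.5 equiv), DMF, rt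
Reagents that add atoms: tert-butylchlorodimethylsilane, CC(C)(C)[Si](C)(C)Cl
Why: Imidazole-promoted silyl ether formation on a secondary allylic alcohol is routine and introduces the bulky group that later biases the ring closure and survives the enolate chemistry.

Step 7
Reactants: 10 methyl (3S,4E)-6-(tert-butoxycarbonyloxy)-3-(tert-butyldimethylsilyloxy)-6-methylhept-4-enoate
Product: 11 (3S,4E)-6-(tert-butoxycarbonyloxy)-3-(tert-butyldimethylsilyloxy)-6-methylhept-4-enoic acid
Conditions: LiOH·H2O (2 equiv), THF/H2O 3:1, 0 °C → rt; 0.5 M HCl to pH 4 at 0 °C; used at once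
Reagents that add atoms: lithium hydroxide, [Li+].[OH-] (hydroxide oxygen of the acid)
Why: Saponification should cleave the unhindered methyl ester selectively, because the di-tertiary carbonate is too hindered for hydroxide and the β-silyloxy ester does not undergo E1cB at this temperature.

Step 8
Reactants: 11 (3S,4E)-6-(tert-butoxycarbonyloxy)-3-(tert-butyldimethylsilyloxy)-6-methylhept-4-enoic acid
Product: 12 (4S,5R)-4-(tert-butyldimethylsilyloxy)-5-(2-methylprop-1-enyl)oxolan-2-one
Conditions: Pd2(dba)3·CHCl3 (2.5 mol %), PPh3 (15 mol %), THF, 0 °C → rt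
Reagents that add atoms: none
Why: Zerovalent palladium ionises the tertiary allylic carbonate with loss of CO2, the liberated tert-butoxide deprotonates the acid, and the C16 carboxylate attacks C13 of the C13–C15 π-allyl on the face opposite the metal (intramolecular Tsuji–Trost allylic substitution, i.e. palladium-catalysed allylic lactonisation). The single ring closes in 5-exo fashion through the O–C13 bond, whereas attack at C15 would require a seven-membered lactone spanning the syn-configured allyl unit and should not compete. The new stereocentre C13 is controlled by the C12 silyloxy centre: the two diastereomeric π-allyl complexes interconvert through the η1 form at C15, whose two methyls are identical, so both can drain through the transition state that keeps the palladium-bound isobutenyl unit and the bulky silyl ether on opposite faces of the forming ring. Because the allylic lactone can re-ionise, the trans isomer is also expected to be the thermodynamic sink. The step needs trans diastereoselectivity and ring closure faster than β-hydride loss to the diene; the short tether, the carboxylate generated within the ion pair and the size of the silyl group are what should secure both.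

Step 9
Reactants: 12 (4S,5R)-4-(tert-butyldimethylsilyloxy)-5-(2-methylprop-1-enyl)oxolan-2-one; 13 acetaldehyde
Product: 15 (3S,4S,5R)-4-(tert-butyldimethylsilyloxy)-3-(1-hydroxyethyl)-5-(2-methylprop-1-enyl)oxolan-2-one (3,4-trans; both carbinol epimers), via lithium enolate 14 (not isolated)
Conditions: LiN(SiMe3)2 (1.1 equiv), THF, −78 °C; CH3CHO (3 equiv), −78 °C; AcOH quench at −78 °C
Reagents that add atoms: lithium bis(trimethylsilyl)amide, [Li]N([Si](C)(C)C)[Si](C)(C)C (lithium, in 14 only)
Why: Lithium enolate aldol addition at −78 °C, where 3-silyloxy-γ-lactone enolates of the 2-deoxyribonolactone type are known to persist without β-elimination; acetaldehyde should approach anti to the C12 silyloxy group, and the carbinol configuration is irrelevant because it is removed in step 10.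

Step 10
Reactants: 15 (3S,4S,5R)-4-(tert-butyldimethylsilyloxy)-3-(1-hydroxyethyl)-5-(2-methylprop-1-enyl)oxolan-2-one
Product: 17 (3E,4S,5R)-3-ethylidene-4-(tert-butyldimethylsilyloxy)-5-(2-methylprop-1-enyl)oxolan-2-one, via mesylate 16 (not isolated)
Conditions: MsCl (1.5 equiv), Et3N (3 equiv), CH2Cl2, 0 °C; then DBU (2 equiv), 0 °C → rt
Reagents that add atoms: methanesulfonyl chloride, CS(=O)(=O)Cl (in 16 only)
Why: Mesylation followed by DBU-induced E1cB elimination should expel the mesylate rather than the much poorer ring silyloxide and give mainly the (E)-ethylidene lactone; any (Z)-isomer is carried on, because both converge on one dienolate in step 11.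

Step 11
Reactants: 17 (3E,4S,5R)-3-ethylidene-4-(tert-butyldimethylsilyloxy)-5-(2-methylprop-1-enyl)oxolan-2-one
Product: 19 (4S,5R)-2,4-bis(tert-butyldimethylsilyloxy)-3-ethenyl-5-(2-methylprop-1-enyl)-4,5-dihydrofuran, via lithium dienolate 18 (not isolated)
Conditions: LiN(iPr)2 (1.2 equiv), THF/DMPU 5:1, −78 °C; TBSCl (1.3 equiv), −78 → 0 °C; pentane, filtration, used without chromatography
Reagents that add atoms: tert-butylchlorodimethylsilane, CC(C)(C)[Si](C)(C)Cl; lithium diisopropylamide, CC(C)N([Li])C(C)C (lithium, in 18 only)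
Why: Kinetic γ-deprotonation at C9 and O-silylation is the standard preparation of ester-derived silyl dienol ethers (silyl ketene acetal formation); low temperature and prompt trapping should keep the C12 silyloxide in place, and the alkene geometry of 17 is erased.

Step 12
Reactants: 20 nerol; 21 (E)-3-methylpent-2-enoic acid
Product: 22 neryl (E)-3-methylpent-2-enoate [(2Z)-3,7-dimethylocta-2,6-dien-1-yl (E)-3-methylpent-2-enoate]
Conditions: DCC (1.1 equiv), DMAP (0.1 equiv), CH2Cl2, 0 °C → rt
Reagents that add atoms: none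
Why: Steglich esterification of a primary allylic alcohol is mild enough that the β,β-disubstituted enoate should keep its (E)-geometry and nerol its (Z)-geometry.

Step 13
Reactants: 22 neryl (E)-3-methylpent-2-enoate
Product: 23 (2Z,6E)-8-hydroxy-3,7-dimethylocta-2,6-dien-1-yl (E)-3-methylpent-2-enoate
Conditions: SeO2 (0.3 equiv), t-BuOOH (3 equiv), salicylic acid (0.1 equiv), CH2Cl2, rt
Reagents that add atoms: tert-butyl hydroperoxide, CC(C)(C)OO (terminal oxygen source, relayed through catalytic SeO2, O=[Se]=O)
Why: Riley allylic oxidation (ene reaction, then 2,3-shift) attacks the electron-rich terminal isopropylidene rather than the ester-deactivated C2=C3 alkene or the enoate and functionalises the (E)-methyl, which fixes the 6E geometry; any over-oxidised enal is combined with the product of step 14.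

Step 14
Reactants: 23 (2Z,6E)-8-hydroxy-3,7-dimethylocta-2,6-dien-1-yl (E)-3-methylpent-2-enoate
Product: 24 (2Z,6E)-3,7-dimethyl-8-oxoocta-2,6-dien-1-yl (E)-3-methylpent-2-enoate
Conditions: MnO2 (15 equiv), CH2Cl2, rt
Reagents that add atoms: none
Why: MnO2 allylic oxidation should convert the primary allylic alcohol into the enal without affecting the esters or any alkene geometry.

Step 15
Reactants: 19 (4S,5R)-2,4-bis(tert-butyldimethylsilyloxy)-3-ethenyl-5-(2-methylprop-1-enyl)-4,5-dihydrofuran; 24 (2Z,6E)-3,7-dimethyl-8-oxoocta-2,6-dien-1-yl (E)-3-methylpent-2-enoate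
Product: 26 (2Z,6E,8S)-10-[(3E,4S,5R)-4-(tert-butyldimethylsilyloxy)-5-(2-methylprop-1-enyl)-2-oxooxolan-3-ylidene]-8-hydroxy-3,7-dimethyldeca-2,6-dien-1-yl (E)-3-methylpent-2-enoate, via O-trichlorosilyl ether 25 (not isolated)
Conditions: SiCl4 (1.5 equiv), the bisphosphoramide of step 5 (5 mol %, same antipode), iPr2NEt (10 mol %), CH2Cl2, −78 °C; sat. aq. NaHCO3
Reagents that add atoms: silicon tetrachloride, Cl[Si](Cl)(Cl)Cl (in 25 only)
Why: In this catalytic enantioselective vinylogous Mukaiyama aldol the fully substituted α-carbon C11 should direct bond formation to the γ-carbon C9, the chiral trichlorosilyl cation exposes the Si face of the enal so that C8 is set as (S) by the catalyst (the remote C12 and C13 centres should matter little), and reaction through the s-trans dienolate regenerates the lactone with the (E)-C10=C11 alkene.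

Step 16
Reactants: 26 the C8 alcohol of step 15
Product: 27 (2Z,6E,8S)-8-acetoxy-10-[(3E,4S,5R)-4-(tert-butyldimethylsilyloxy)-5-(2-methylprop-1-enyl)-2-oxooxolan-3-ylidene]-3,7-dimethyldeca-2,6-dien-1-yl (E)-3-methylpent-2-enoate
Conditions: Ac2O (3 equiv), pyridine (6 equiv), DMAP (0.05 equiv), CH2Cl2, 0 °C
Reagents that add atoms: acetic anhydride, CC(=O)OC(C)=O
Why: DMAP-catalysed acetylation of the secondary allylic alcohol runs under weakly basic conditions that should not trigger vinylogous elimination across C8–C9.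

Step 17
Reactants: 27 the silyl-protected acetate of step 16
Product: 28 (2Z,6E,8S)-8-acetoxy-10-[(3E,4S,5R)-4-hydroxy-5-(2-methylprop-1-enyl)-2-oxooxolan-3-ylidene]-3,7-dimethyldeca-2,6-dien-1-yl (E)-3-methylpent-2-enoate (target)
Conditions: HF·pyridine, pyridine, THF, 0 °C → rt
Reagents that add atoms: none
Why: Fluoride-mediated desilylation under buffered acidic conditions should free the C12 hydroxyl while leaving the acetate, both esters and the base-sensitive β-acetoxy alkylidene lactone untouched; no stereocentre is affected.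

**Compound list**
1 | 2-methylbut-3-yn-2-ol | CC(C)(O)C#C | starting material
2 | dilithium alkoxide-acetylide of 1 | [Li]C#CC(C)(C)O[Li] | intermediate
3 | 4-methylpent-2-yne-1,4-diol | CC(C)(O)C#CCO | intermediate
4 | (E)-4-methylpent-2-ene-1,4-diol | CC(C)(O)/C=C/CO | intermediate
5 | (E)-4-hydroxy-4-methylpent-2-enal | CC(C)(O)/C=C/C=O | intermediate
6 | (E)-tert-butyl (2-methyl-5-oxopent-3-en-2-yl) carbonate | CC(C)(C)OC(=O)OC(C)(C)/C=C/C=O | intermediate
7 | 1-(tert-butyldimethylsilyloxy)-1-methoxyethene | C=C(OC)O[Si](C)(C)C(C)(C)C | starting material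
8 | O-trichlorosilyl aldolate of 9 | COC(=O)C[C@H](O[Si](Cl)(Cl)Cl)/C=C/C(C)(C)OC(=O)OC(C)(C)C | intermediate
9 | methyl (3S,4E)-6-(tert-butoxycarbonyloxy)-3-hydroxy-6-methylhept-4-enoate | COC(=O)C[C@H](O)/C=C/C(C)(C)OC(=O)OC(C)(C)C | intermediate
10 | methyl (3S,4E)-6-(tert-butoxycarbonyloxy)-3-(tert-butyldimethylsilyloxy)-6-methylhept-4-enoate | COC(=O)C[C@H](O[Si](C)(C)C(C)(C)C)/C=C/C(C)(C)OC(=O)OC(C)(C)C | intermediate
11 | (3S,4E)-6-(tert-butoxycarbonyloxy)-3-(tert-butyldimethylsilyloxy)-6-methylhept-4-enoic acid | OC(=O)C[C@H](O[Si](C)(C)C(C)(C)C)/C=C/C(C)(C)OC(=O)OC(C)(C)C | intermediate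
12 | (4S,5R)-4-(tert-butyldimethylsilyloxy)-5-(2-methylprop-1-enyl)oxolan-2-one | C1C(=O)O[C@H](C=C(C)C)[C@H]1O[Si](C)(C)C(C)(C)C | intermediate
13 | acetaldehyde | CC=O | starting material
14 | lithium enolate of 12 | C1=C(O[Li])O[C@H](C=C(C)C)[C@H]1O[Si](C)(C)C(C)(C)C | intermediate
15 | (3S,4S,5R)-4-(tert-butyldimethylsilyloxy)-3-(1-hydroxyethyl)-5-(2-methylprop-1-enyl)oxolan-2-one (carbinol epimers) | CC(O)[C@@H]1C(=O)O[C@H](C=C(C)C)[C@H]1O[Si](C)(C)C(C)(C)C | intermediate
16 | mesylate of 15 | CC(OS(C)(=O)=O)[C@@H]1C(=O)O[C@H](C=C(C)C)[C@H]1O[Si](C)(C)C(C)(C)C | intermediate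
17 | (3E,4S,5R)-3-ethylidene-4-(tert-butyldimethylsilyloxy)-5-(2-methylprop-1-enyl)oxolan-2-one | C/C=C1/C(=O)O[C@H](C=C(C)C)[C@H]1O[Si](C)(C)C(C)(C)C | intermediate
18 | lithium dienolate of 17 | C=CC1=C(O[Li])O[C@H](C=C(C)C)[C@H]1O[Si](C)(C)C(C)(C)C | intermediate
19 | (4S,5R)-2,4-bis(tert-butyldimethylsilyloxy)-3-ethenyl-5-(2-methylprop-1-enyl)-4,5-dihydrofuran | C=CC1=C(O[Si](C)(C)C(C)(C)C)O[C@H](C=C(C)C)[C@H]1O[Si](C)(C)C(C)(C)C | intermediate
20 | nerol | CC(C)=CCC/C(C)=C\CO | starting material
21 | (E)-3-methylpent-2-enoic acid | CC/C(C)=C/C(=O)O | starting material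
22 | neryl (E)-3-methylpent-2-enoate | CC/C(C)=C/C(=O)OC/C=C(/C)CCC=C(C)C | intermediate
23 | (2Z,6E)-8-hydroxy-3,7-dimethylocta-2,6-dien-1-yl (E)-3-methylpent-2-enoate | CC/C(C)=C/C(=O)OC/C=C(/C)CC/C=C(\C)CO | intermediate
24 | (2Z,6E)-3,7-dimethyl-8-oxoocta-2,6-dien-1-yl (E)-3-methylpent-2-enoate | CC/C(C)=C/C(=O)OC/C=C(/C)CC/C=C(\C)C=O | intermediate
25 | O-trichlorosilyl ether of 26 | CC/C(C)=C/C(=O)OC/C=C(/C)CC/C=C(\C)[C@H](C/C=C1/C(=O)O[C@H](C=C(C)C)[C@H]1O[Si](C)(C)C(C)(C)C)O[Si](Cl)(Cl)Cl | intermediate
26 | (2Z,6E,8S)-10-[(3E,4S,5R)-4-(tert-butyldimethylsilyloxy)-5-(2-methylprop-1-enyl)-2-oxooxolan-3-ylidene]-8-hydroxy-3,7-dimethyldeca-2,6-dien-1-yl (E)-3-methylpent-2-enoate | CC/C(C)=C/C(=O)OC/C=C(/C)CC/C=C(\C)[C@H](C/C=C1/C(=O)O[C@H](C=C(C)C)[C@H]1O[Si](C)(C)C(C)(C)C)O | intermediate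
27 | (2Z,6E,8S)-8-acetoxy-10-[(3E,4S,5R)-4-(tert-butyldimethylsilyloxy)-5-(2-methylprop-1-enyl)-2-oxooxolan-3-ylidene]-3,7-dimethyldeca-2,6-dien-1-yl (E)-3-methylpent-2-enoate | CC/C(C)=C/C(=O)OC/C=C(/C)CC/C=C(\C)[C@H](C/C=C1/C(=O)O[C@H](C=C(C)C)[C@H]1O[Si](C)(C)C(C)(C)C)OC(C)=O | intermediate
28 | (2Z,6E,8S)-8-acetoxy-10-[(3E,4S,5R)-4-hydroxy-5-(2-methylprop-1-enyl)-2-oxooxolan-3-ylidene]-3,7-dimethyldeca-2,6-dien-1-yl (E)-3-methylpent-2-enoate | CC/C(C)=C/C(=O)OC/C=C(/C)CC/C=C(\C)[C@H](C/C=C1/C(=O)O[C@H](C=C(C)C)[C@H]1O)OC(C)=O | target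

**Step count and risks**
Total: 17 steps. Longest linear sequence: 14 steps (steps 1–11, then 15–17); the C1–C8 enal 24 takes 3 steps (12–14).

Step 15. What may go wrong: bond formation through the hindered α-carbon C11 instead of C9, erosion of catalyst control over the C8 face, or formation of the (Z)-alkylidene through the s-cis dienolate. The fallback sets out from 24 and 12 and returns at 26. Enal 24 would be converted by an Sn(OTf)2–chiral diamine-promoted Mukaiyama aldol with 1-(ethylsulfanyl)-1-(trimethylsilyloxy)ethene (diamine antipode chosen for the 8S carbinol) into S-ethyl (3S,4E,8Z)-3-hydroxy-4,8-dimethyl-10-[(E)-3-methylpent-2-enoyloxy]deca-4,8-dienethioate F1. Silylation with Et3SiCl and imidazole would give its triethylsilyl ether F2, and Fukuyama reduction (Et3SiH, Pd/C, acetone) would give (2Z,6E,8S)-3,7-dimethyl-10-oxo-8-(triethylsilyloxy)deca-2,6-dien-1-yl (E)-3-methylpent-2-enoate F3 without touching the enoate ester. Addition of lithium enolate 14 to F3 would give the aldol adduct F4. Mesylation to its mesylate F5 and DBU elimination as in step 10 should give the (E)-alkylidene lactone carrying the C8 triethylsilyl ether F6, in which the geometry is now set by the elimination. PPTS in methanol would then remove only the triethylsilyl group and deliver 26.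

Step 8. What may go wrong: β-hydride loss from the π-allyl to the 4,6-dienoic acid outrunning ring closure, or a low trans to cis preference at C13. The fallback sets out from 10 and returns at 12. Ozonolysis of the single alkene of 10 (O3, CH2Cl2, −78 °C; PPh3) would give methyl (S)-3-(tert-butyldimethylsilyloxy)-4-oxobutanoate F7. Non-chelation-controlled Grignard addition of 2-methylprop-1-enylmagnesium bromide at −78 °C should give mainly the 3,4-anti adduct methyl (3S,4R)-3-(tert-butyldimethylsilyloxy)-4-hydroxy-6-methylhept-5-enoate F8, which lactonises on warming or with catalytic PPTS to 12. C13 is then set by carbonyl addition and the ring by acyl substitution instead of the allyl-palladium closure.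

Step 11. What may go wrong: expulsion of the C12 silyloxide from lithium dienolate 18, giving a 3-vinylbutenolide, before O-silylation. The fallback sets out from 17 and returns at 19. The silyl ether of 17 would be cleaved with HF·pyridine to (3E,4S,5R)-3-ethylidene-4-hydroxy-5-(2-methylprop-1-enyl)oxolan-2-one F9. Double deprotonation with LiN(iPr)2 (2.2 equiv, THF/DMPU, −78 °C) would give the dilithium alkoxide–dienolate F10, in which the C12 oxide can no longer act as a leaving group, and silylation of both oxygens with TBSCl (2.5 equiv) gives 19.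

**Further compounds**
F1 | step 15 | S-ethyl (3S,4E,8Z)-3-hydroxy-4,8-dimethyl-10-[(E)-3-methylpent-2-enoyloxy]deca-4,8-dienethioate | CC/C(C)=C/C(=O)OC/C=C(/C)CC/C=C(\C)[C@H](CC(=O)SCC)O
F2 | step 15 | triethylsilyl ether of F1 | CC/C(C)=C/C(=O)OC/C=C(/C)CC/C=C(\C)[C@H](CC(=O)SCC)O[Si](CC)(CC)CC
F3 | step 15 | (2Z,6E,8S)-3,7-dimethyl-10-oxo-8-(triethylsilyloxy)deca-2,6-dien-1-yl (E)-3-methylpent-2-enoate | CC/C(C)=C/C(=O)OC/C=C(/C)CC/C=C(\C)[C@H](CC=O)O[Si](CC)(CC)CC
F4 | step 15 | aldol adduct of 14 and F3 (C10 carbinol epimers) | CC/C(C)=C/C(=O)OC/C=C(/C)CC/C=C(\C)[C@H](CC(O)[C@@H]1C(=O)O[C@H](C=C(C)C)[C@H]1O[Si](C)(C)C(C)(C)C)O[Si](CC)(CC)CC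
F5 | step 15 | mesylate of F4 | CC/C(C)=C/C(=O)OC/C=C(/C)CC/C=C(\C)[C@H](CC(OS(C)(=O)=O)[C@@H]1C(=O)O[C@H](C=C(C)C)[C@H]1O[Si](C)(C)C(C)(C)C)O[Si](CC)(CC)CC
F6 | step 15 | 8-O-triethylsilyl ether of 26 | CC/C(C)=C/C(=O)OC/C=C(/C)CC/C=C(\C)[C@H](C/C=C1/C(=O)O[C@H](C=C(C)C)[C@H]1O[Si](C)(C)C(C)(C)C)O[Si](CC)(CC)CC
F7 | step 8 | methyl (S)-3-(tert-butyldimethylsilyloxy)-4-oxobutanoate | COC(=O)C[C@H](O[Si](C)(C)C(C)(C)C)C=O
F8 | step 8 | methyl (3S,4R)-3-(tert-butyldimethylsilyloxy)-4-hydroxy-6-methylhept-5-enoate | COC(=O)C[C@H](O[Si](C)(C)C(C)(C)C)[C@H](O)C=C(C)C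
F9 | step 11 | (3E,4S,5R)-3-ethylidene-4-hydroxy-5-(2-methylprop-1-enyl)oxolan-2-one | C/C=C1/C(=O)O[C@H](C=C(C)C)[C@H]1O
F10 | step 11 | dilithium alkoxide–dienolate of F9 | C=CC1=C(O[Li])O[C@H](C=C(C)C)[C@H]1O[Li]
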